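Compare the pace at which second end groups catch a first end group with the pace at which that group strays by itself. You asked for a quick number for west and your hunch is the cold, which this ratio does not test, so I leave the cold as a guess and reckon the share of first end groups that reaches links, taking the first pace to grow with the second end groups present and the second pace not to, so that their ratio behaves like a ratio of two time constants.

| flask | first end groups | second end groups | temperature | remark | time |
|---|---|---|---|---|---|
| larch | 0.33 M | 1 equiv | 90 °C | run made earlier |  |
| west | 0.30 M | 4.00 equiv | 50 °C |  | 4.0 min |
| east | 0.10 M | 0.670 equiv | 60 °C |  | 4.0 min |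
| south-west | 1.0 M | 2.00 equiv | 105 °C |  | 4.0 min |
| north | 0.30 M | 1.00 equiv | 90 °C |  | 4.0 min |
| south-east | 0.080 M | 0.500 equiv | 120 °C |  | 4.0 min |

- larch (time / s: links / %, first end groups / %): 10.0: 46.1, 42.5; 15.0: 52.8, 33.5; 30.0: 54.5, 19.3; 50.0: 50.6, 12.4; 60.0: 48.3, 9.7; 80.0: 44.0, 7.6

(scatter of a reading: 0.5 percentage points)

- the earlier runs do not show what temperature does; that part of a forecast is a guess

1. the flasks by amount of links, in percent of the first end groups charged, highest first, at 4.0 min (west / east / south-west / north / south-east)
2. the amount of links, in percent of the first end groups charged of the flask you put first, at 4.0 min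
3. the amount of links, in percent of the first end groups charged of the flask you put last, at 4.0 min

I calibrate on the first larch reading, because links later fall, from 54.5% to 44.0%, and that fall mixes into any later count. At 10.0 s larch shows 46.1% of links and 11.4% unaccounted for, which would be 4.04 links per stray group if all of it were stray groups, but part of it may be links already lost, so I hold this as a low reading. Over that stretch second end groups average 0.235 M. Dividing gives the catch number, a selectivity factor: links made per stray group, per unit of mean second end groups, 17.2 L mol⁻¹.

West holds a mean of 1.05 M if each first end group takes one second end group, so its ratio is 18.1 and the share reaching links is 94.8%. The mean costs little, because the share runs from 95.4% at the start to 93.9% at the end. West is cooler than larch, and what that does is my guess, but at larch's pace, 0.429 L mol⁻¹ s⁻¹, the half-life of first end groups is 1.54 s, and the time holds 156 of those, which leaves the cooling much room. I commit to that share for west, though it is reckoned at larch's temperature and says nothing of what links lose after they are made.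

The forecast gives west > east > north > south-west > south-east, with 78% first, below my figure, and 0.1% last, reasoning “cool with excess second end groups, so conversion is complete and loss small”.

The flasks give west > south-west > east > north > south-east, with west at 96.0% and south-east at 8.22%.

    first end groups + second end groups → links (k = 0.370 L mol⁻¹ s⁻¹, Ea = 52.0 kJ mol⁻¹)
    first end groups + second end groups → rings, rate k2*[first end groups] as long as [second end groups] is above zero (k = 0.00745 s⁻¹, Ea = 91.0 kJ mol⁻¹)
    first end groups ⇌ dormant form (K = 3.00, k = 0.00635 s⁻¹, Ea = 95.0 kJ mol⁻¹, ΔH = −23.0 kJ mol⁻¹)
    links ⇌ isomer of the product (K = 1.40, k = 0.00838 s⁻¹, Ea = 98.0 kJ mol⁻¹, ΔH = −45.0 kJ mol⁻¹)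
    2 second end groups → self-condensation product (k = 0.0443 L mol⁻¹ s⁻¹, Ea = 76.0 kJ mol⁻¹)
    (constants at 90 °C)

West's links stand 1.2 percentage points above my share, and at 4.00 min links and isomer of the product in west together make 99.2%, more than that share, while second end groups stand at 39% of their own charge, below the 75.0% my mean assumed. North runs at larch's temperature with a mean of 0.150 M, so the catch number gives it a ratio of 2.58 and a share of 72.1%. In north at 4.00 min, links at 30.3% and isomer of the product at 38.7% together make 71.5% of the 96.5% converted.

(The data are calculated for substances that don't exist; the scatter is artificial.)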